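**Equal product.** The spring run, with 1.51 times the free catalyst of the winter run, reached the winter run's 27 % of product 1.47 times sooner, the spring time being interpolated between its readings. I started from these two ratios; the new flask is asked about at one conversion, not at one time.

| flask | starting material | partner | protic impurity | free catalyst | remark |
|---|---|---|---|---|---|
| winter | 0.30 M | 0.33 M | 0.060 M | 6.5 mM | run made earlier |
| spring | 0.30 M | 0.33 M | 0.060 M | 9.8 mM | run made earlier |
| flask | 0.30 M | 0.330 M | 0.0600 M | 13 mM |  |

| winter: time / d | winter: product / % | spring: time / d | spring: product / % |
|---|---|---|---|
| 0.250 | 5 | 0.500 | 22 |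
| 0.417 | 9 | 1.04 | 35 |
| 0.625 | 15 | 1.67 | 42 |
| 1.04 | 27 | 2.08 | 43 |
| 1.67 | 32 | 2.50 | 44 |
| 2.50 | 35 | 3.00 | 45 |
| 4.00 | 39 | 4.00 | 45 |

(scatter of a reading: 1.5 percentage points)

- apparent order in free catalyst when 20 % of the starting material are converted (percent change of the rate of making product for one percent more free catalyst charged)
- apparent order in partner when 20 % of the starting material are converted (percent change of the rate of making product for one percent more partner charged)

- the numbers in the tables scatter by 1.5 percentage points (one standard deviation)
- what has left starting material counts as converted, also if it is not yet product
- no earlier run changes the charge of partner; that part of a forecast is a guess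

**Two ways.** The logarithm of the time ratio over the logarithm of the catalyst ratio came to 0.938, and I called this number n, the equal-progress order. The readings show product, not conversion, so equal product stood in for equal conversion. The second way compared equal times: at 0.500 d the spring run stood at 22 % and the winter run, interpolated, at 11.4 %, which gave an order of 1.60.

**Which cheats.** The two ways parted, and I distrusted the equal-time figure: it set the spring run at 22 % of product against the winter run at 11.4 %, two different stages. I stood by 0.938 for free catalyst. No run varied the partner, so I had no reckoning for it.

**The forecast.** The forecast gave 1.7 for free catalyst and 0.5 for partner, reasoning that “1.5 times the catalyst doubles the rate”. That is the equal-time way, where my own figure was 1.60.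

**The flask.** The simulation gave 1.2 in free catalyst and 0.17 in partner.

    starting material + free catalyst ⇌ free catalyst + open intermediate (K = 1.40, k = 0.00310 M⁻¹ s⁻¹)
    starting material + protic impurity → quenched substrate (k = 1.10 × 10⁻⁴ M⁻¹ s⁻¹)
    free catalyst + open intermediate ⇌ catalyst intermediate (K = 1.50 M⁻¹, k = 0.00360 M⁻¹ s⁻¹)
    partner + catalyst intermediate → free catalyst + product (k = 0.0380 M⁻¹ s⁻¹)
    open intermediate → decomposed reagent (k = 2.40 × 10⁻⁵ s⁻¹)

At 0.600 d the flask held 98.8 % of its catalyst as free catalyst, the resting state, and 1.20 % as catalyst intermediate. Carried from the winter run with n, my estimate put 27 % of product in the flask at 0.543 d, an extrapolation; the flask itself held 34.4 % of product at 0.600 d.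

The readings were generated by integration on assumed constants; the scatter is artificial.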